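The synthesis rests on cutting the C8a–C11 bond of the norbornane (phenanthrene-type locants; C11 is the bridging CH2). The key step exploits that the quaternary bridgehead C8a belongs to ring B as well as to ring C: as the α-carbon of a C9 ketone it becomes an enolate carbon that lies 1,4 across ring C from C6, which carries a CH2OTs arm. One intramolecular alkylation creates the quaternary bridgehead and closes both five-membered rings of the bicyclo[2.2.1]heptane. The precursor is a trans-anti-trans perhydrophenanthrenone, assembled by a quinone Diels–Alder reaction, with the 5-methoxy, 8-isopropyl and ring-A stereocentres already set.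

Key step: step 22

Remarks
- Locants: ring A = C1 (CHBr), C2, C3 (CHOH), C4 (C(Me)OH), C4a, C10a (C–Me); ring B = C4a, C4b, C8a, C9, C10, C10a; ring C = C4b, C5 (CHOMe), C6, C7, C8 (CH-iPr), C8a; C11 bridges C6 and C8a. α is the face of the 10a-methyl group, β the opposite one. The target has 1α-Br (equatorial), 3β-OH, 4α-OH/4β-Me, H-4a β, H-4b α, 5α-OMe, 8α-iPr and C11 on the β-face.
- Assumption: step 1 follows the usual steric-shielding model of diarylprolinol silyl ether catalysis; if the sense of induction proves opposite, the (R)-catalyst is used.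
- Compounds 1, 2, 5, 7 and 12 and all reagents are commercial. Hydrazones 30 and 33 are drawn without C=N geometry; borane 24 is drawn as the monoalkylborane.

Step 1
Reactants: 1 3-methylbutanal; 2 but-3-en-2-one
Product: 3 (S)-5-oxo-2-(propan-2-yl)hexanal
Conditions: (S)-α,α-diphenylprolinol TMS ether (5 mol %), ethyl 3,4-dihydroxybenzoate (20 mol %), neat, 4 °C
Reagents that add atoms: none
Why: Enamine-catalysed asymmetric Michael addition; the bulky group of the (S)-catalyst shields one face of the E-enamine of 1, so the enone should add from the open face and set the S centre that becomes C8.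

Step 2
Reactants: 3 (S)-5-oxo-2-(propan-2-yl)hexanal
Product: 4 (S)-4-(propan-2-yl)cyclohex-2-en-1-one ((S)-cryptone)
Conditions: LiOH (cat.), iPrOH, 25 °C
Reagents that add atoms: none
Why: Intramolecular aldol condensation (ring-closing half of a Robinson annulation); the existing centre ends up γ to the carbonyl and should not epimerise under this mild base.

Step 3
Reactants: 4 (S)-cryptone; 5 benzyl chloromethyl ether
Product: 6 (4S,6S)-6-[(benzyloxy)methyl]-4-(propan-2-yl)cyclohex-2-en-1-one (4,6-trans)
Conditions: LDA, THF, −78 °C; then 5, DMPU, −78 → −30 °C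
Reagents that add atoms: none
Why: Kinetic α′-enolate alkylation; the cross-conjugated lithium dienolate should be alkylated axially on the face away from the pseudo-equatorial isopropyl group, placing CH2OBn trans to it.

Step 4
Reactants: 6 trans-6-(benzyloxymethyl)cryptone; 7 vinylmagnesium bromide
Product: 8 trimethylsilyl enol ether of 6-(benzyloxymethyl)-3-ethenyl-4-isopropylcyclohexanone (C1=C2 enol ether; 3-vinyl trans to 4-isopropyl; 4,6-trans)
Conditions: 7, CuBr·SMe2 (10 mol %), TMSCl, THF, −78 °C; Et3N quench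
Reagents that add atoms: chlorotrimethylsilane, C[Si](C)(C)Cl
Why: Copper-catalysed conjugate addition with in situ enolate silylation; vinyl adds to C3 anti to the neighbouring isopropyl group, and the enolate is fixed regiospecifically as the C1=C2 silyl enol ether (the C3 centre is erased in step 5).

Step 5
Reactants: 8 silyl enol ether
Product: 9 (4S,6S)-6-[(benzyloxy)methyl]-3-ethenyl-4-(propan-2-yl)cyclohex-2-en-1-one
Conditions: Pd(OAc)2 (10 mol %), O2 (1 atm), DMSO, 25 °C
Reagents that add atoms: none
Why: Saegusa–Ito oxidation (palladium enolate, β-hydride elimination) restores the C2=C3 double bond and gives the 3-vinyl dienone without touching C4 or C6.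

Step 6
Reactants: 9 3-vinyl dienone
Product: 10 (1R,4S,6S)-6-[(benzyloxy)methyl]-3-ethenyl-4-(propan-2-yl)cyclohex-2-en-1-ol (OH trans to CH2OBn, cis to isopropyl)
Conditions: NaBH4, CeCl3·7H2O, MeOH, −78 → 0 °C
Reagents that add atoms: none
Why: Luche 1,2-reduction; A(1,2) strain with the 3-vinyl group holds isopropyl pseudo-axial and CH2OBn equatorial, and axial hydride attack on this half-chair should give the pseudo-equatorial alcohol, trans to CH2OBn.

Step 7
Reactants: 10 dienol
Product: 11 methyl ether of 10 (1-vinylcyclohexene diene; allylic OMe cis to isopropyl, trans to CH2OBn)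
Conditions: NaH, MeI, THF, 0 → 25 °C
Reagents that add atoms: iodomethane, CI
Why: Williamson etherification of the secondary alkoxide; no stereocentre is affected.

Step 8
Reactants: 11 diene; 12 2-methoxy-5-methyl-1,4-benzoquinone
Product: 13 cis-fused adduct: 6β-[(benzyloxy)methyl]-3,5α-dimethoxy-10aα-methyl-8α-(propan-2-yl)-4a,4b,5,6,7,8,10,10a-octahydrophenanthrene-1,4-dione (H-4a α, H-4b α; C2=C3 and C8a=C9)
Conditions: toluene (1 M), BHT (cat.), 100 °C, sealed tube
Reagents that add atoms: none
Why: Thermal endo Diels–Alder reaction on the methyl-bearing quinone double bond (the methoxy-bearing one is deactivated as a vinylogous ester); the unsubstituted diene terminus bonds to C–Me, which is β to the more electrophilic carbonyl, the quinone approaches the diene face opposite the pseudo-axial isopropyl and the methoxy group, and endo overlap places H-4b, H-4a and the angular methyl cis.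

Step 9
Reactants: 13 cis-fused adduct
Product: 14 trans-fused isomer of 13 (H-4a β, H-4b α)
Conditions: NaOMe (0.1 equiv), MeOH–THF, 0 °C; AcOH
Reagents that add atoms: none
Why: Base-mediated epimerisation at C4a through the C4 enolate (thermodynamic control, as for classical methoxyquinone adducts); it should give the trans fusion with C4 and C5 both equatorial on ring B, since C10a is quaternary and methoxide exchange at C3 is degenerate.

Step 10
Reactants: 14 trans-fused ene-dione
Product: 15 4α-hydroxy-4β-methyl carbinol of 14 (3-methoxy-2-en-1-one retained)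
Conditions: MeLi, CeCl3, THF, −78 °C
Reagents that add atoms: methyllithium, [Li]C
Why: Organocerium 1,2-addition; the C1 carbonyl is deactivated as a vinylogous ester so only C4 reacts, the weakly basic reagent avoids enolisation at C4a, and attack from the β-face, away from the 1,3-related axial angular methyl, gives the 4β-methyl-4α-ol.

Step 11
Reactants: 15 hydroxy vinylogous ester
Product: 16 α′-hydroxy enone: 4α-hydroxy-4β-methyl-1-en-3-one (C1=C2, C3=O; rings B and C as in 14)
Conditions: DIBAL-H, CH2Cl2, −78 → 0 °C; then 1 M HCl, THF, 25 °C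
Reagents that add atoms: water, O
Why: Stork–Danheiser-type transposition; 1,2-reduction of the vinylogous ester carbonyl, then acid hydrolysis of the enol ether with loss of the allylic C1 oxygen, gives the transposed enone without creating a stereocentre.

Step 12
Reactants: 16 α′-hydroxy enone
Product: 17 1β,2β-epoxy-4α-hydroxy-4β-methyl-3-ketone
Conditions: 30% H2O2, NaOH (cat.), MeOH, 0 °C
Reagents that add atoms: hydrogen peroxide, OO
Why: Weitz–Scheffer nucleophilic epoxidation; hydroperoxide adds to C1 axially from the β-face, anti to the adjacent axial angular methyl, and closes to the β-epoxide (this configuration is lost again in step 14).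

Step 13
Reactants: 17 epoxy ketone
Product: 18 Δ2-1β,4α-diol (C2=C3 allylic alcohol; 4β-methyl)
Conditions: N2H4·H2O, AcOH (cat.), MeOH, 0 → 25 °C
Reagents that add atoms: none
Why: Wharton transposition; the epoxy-ketone hydrazone fragments with loss of N2 to the allylic alcohol, moving the oxygen from C3 to C1 with retention at C1.

Step 14
Reactants: 18 allylic alcohol
Product: 19 4α-hydroxy-4β-methyl-2-en-1-one (γ-hydroxy enone)
Conditions: MnO2, CH2Cl2, 25 °C
Reagents that add atoms: none
Why: Chemoselective MnO2 oxidation of the secondary allylic alcohol; the tertiary carbinol and the isolated C8a=C9 alkene are inert.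

Step 15
Reactants: 19 γ-hydroxy enone
Product: 21 3β,4α-dihydroxy-4β-methyl-1-ketone, via β-boryl ketone 20 (not isolated)
Conditions: CuCl (5 mol %), Xantphos (5 mol %), NaOtBu (10 mol %), B2pin2, MeOH, THF, 25 °C; then H2O2, pH 7 buffer, 0 °C
Reagents that add atoms: bis(pinacolato)diboron, CC1(C)OB(OC1(C)C)B1OC(C)(C)C(C)(C)O1 (atoms retained only in 20); hydrogen peroxide, OO
Why: Copper-catalysed conjugate borylation followed by stereoretentive C–B oxidation; boryl-copper adds to C3 from the β-face, anti to the pseudo-axial 4α-hydroxyl and the angular methyl, so the 3-hydroxyl is β and trans-diaxial to the 4-hydroxyl.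

Step 16
Reactants: 21 β-hydroxy ketone
Product: 22 3β-(tert-butyldimethylsilyloxy)-4α-hydroxy-1-ketone
Conditions: TBSOTf, 2,6-lutidine, CH2Cl2, −78 → 0 °C
Reagents that add atoms: tert-butyldimethylsilyl triflate, CC(C)(C)[Si](C)(C)OS(=O)(=O)C(F)(F)F
Why: Silylation with a silyl triflate under non-basic conditions protects the secondary hydroxyl without retro-aldol or elimination; the hindered tertiary hydroxyl stays free.

Step 17
Reactants: 22 β-silyloxy ketone
Product: 23 1,1-ethylenedioxy ketal of 22
Conditions: (TMSOCH2)2, TMSOTf (5 mol %), CH2Cl2, −78 → −20 °C; K2CO3, MeOH work-up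
Reagents that add atoms: 1,2-bis(trimethylsilyloxy)ethane, C[Si](C)(C)OCCO[Si](C)(C)C
Why: Noyori ketalisation works at low temperature on hindered ketones and avoids β-elimination of the silyloxy group; any TMS ether on the tertiary hydroxyl is removed in the work-up.

Step 18
Reactants: 23 ketal alkene
Product: 25 9β-alcohol (H-8a β; trans B/C fusion), via C9 alkylborane 24 (not isolated)
Conditions: BH3·THF, THF, 0 → 25 °C; then NaOH, H2O2, 0 → 25 °C
Reagents that add atoms: borane, B (atom retained only in 24); hydrogen peroxide, OO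
Why: Hydroboration–oxidation of the trisubstituted C8a=C9 alkene; boron goes to the less substituted C9 and should add from the β-face, opposite the axial 8-isopropyl and angular methyl (both new centres lose their significance in steps 19 and 22).

Step 19
Reactants: 25 9β-alcohol
Product: 26 9-ketone (ring-B ketone)
Conditions: Dess–Martin periodinane, NaHCO3, CH2Cl2, 25 °C
Reagents that add atoms: none
Why: Dess–Martin oxidation of the only secondary alcohol; tertiary alcohol, ketal and silyl ether are stable.

Step 20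
Reactants: 26 benzyl ether ketone
Product: 27 6β-(hydroxymethyl) ketone
Conditions: H2 (1 atm), Pd/C, EtOAc, 25 °C
Reagents that add atoms: none
Why: Hydrogenolysis of the benzyl ether; no alkene remains, and the ketone, ketal, silyl and methyl ethers are not affected.

Step 21
Reactants: 27 primary alcohol
Product: 28 6β-(tosyloxymethyl) ketone (key-step precursor)
Conditions: TsCl, pyridine, DMAP (cat.), CH2Cl2, 0 → 25 °C
Reagents that add atoms: p-toluenesulfonyl chloride, Cc1ccc(cc1)S(Cl)(=O)=O
Why: Sulfonylation; tosyl chloride reacts with the primary alcohol only, the tertiary hydroxyl being unreactive under these conditions.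

Step 22
Reactants: 28 keto tosylate
Product: 29 tetracyclic C9 ketone with the C8a–C11 bond formed (norbornane closed; 5α-OMe and 8α-iPr endo)
Conditions: KOtBu (2.5 equiv), tBuOH–THF, 25 → 50 °C
Reagents that add atoms: none
Why: Under equilibrating alkoxide conditions the tetrasubstituted C8a=C9 enolate is populated and, with ring C in a boat, its C8a carbon displaces the primary tosylate on C11 by SN2; this is the known intramolecular alkylation of 4-(sulfonyloxymethyl)cyclohexyl ketone enolates to 1-acylbicyclo[2.2.1]heptanes. The single new bond closes both five-membered rings of the norbornane (C8a–C4b–C5–C6–C11 and C8a–C8–C7–C6–C11), each in a 5-(enolexo)-exo-tet mode. The only new stereocentre, quaternary C8a, is dictated by the tether: C11 sits on the β-face at C6 and can reach only the β-lobe of the enolate, so it ends up trans to H-4b. Regioselectivity between the two enolates is needed, and it is secured because the C9=C10 enolate cannot reach the tosylate and returns by proton exchange with tBuOH. C- over O-alkylation follows from ring size (five-membered carbocycle against a bridged seven-membered enol ether), and E2 loss of the β-branched tosylate is limited by the moderate temperature; ketal, silyl ether and tertiary alkoxide are spectators.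

Step 23
Reactants: 29 tetracyclic ketone
Product: 31 deoxygenated tetracycle (C9 = CH2; ketal and silyl ether retained), via N-silyl hydrazone 30 (not isolated)
Conditions: TBSNHNHTBS, Sc(OTf)3 (cat.), 100 °C; then KOtBu, tBuOH, DMSO, 25 → 80 °C
Reagents that add atoms: 1,2-bis(tert-butyldimethylsilyl)hydrazine, CC(C)(C)[Si](C)(C)NN[Si](C)(C)C(C)(C)C (atoms retained only in 30)
Why: Wolff–Kishner reduction in its N-silyl hydrazone variant; the hydrazone of the hindered ketone forms without protic acid that would open the ketal and is reduced by alkoxide in DMSO at moderate temperature, with no stereocentre involved.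

Step 24
Reactants: 31 ketal
Product: 32 C1 ketone (3β-silyloxy retained)
Conditions: PPTS, acetone–H2O, 55 °C
Reagents that add atoms: water, O
Why: Mild acid-catalysed ketal hydrolysis releases the dioxolane, which is strained by its 1,3-diaxial contact with the 3β-silyloxy group, while the hindered secondary silyl ether stays on and keeps the β-oxygen from eliminating.

Step 25
Reactants: 32 C1 ketone
Product: 34 1-bromo-Δ1 alkene (vinyl bromide), via N-silyl hydrazone 33 (not isolated)
Conditions: TBSNHNHTBS, Sc(OTf)3 (cat.), 100 °C; then Br2, BTMG, CH2Cl2, 0 °C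
Reagents that add atoms: 1,2-bis(tert-butyldimethylsilyl)hydrazine, CC(C)(C)[Si](C)(C)NN[Si](C)(C)C(C)(C)C (atoms retained only in 33); bromine, BrBr
Why: Barton-type vinyl halide synthesis from the hydrazone; oxidative bromination generates an α-bromo cation equivalent at C1, which can lose a proton only from C2 because C10a is quaternary.

Step 26
Reactants: 34 vinyl bromide
Product: 35 1α-bromide 3β-silyl ether (equatorial bromide)
Conditions: Mn(dpm)3 (10 mol %), PhSiH3, TBHP, iPrOH, 25 °C
Reagents that add atoms: none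
Why: Mn-catalysed hydrogen-atom-transfer hydrogenation; H• adds to C2 to give the α-bromo radical at C1 and the second hydrogen is delivered under thermodynamic stereocontrol, so bromine should take the equatorial 1α position (the axial alternative is 1,3-diaxial to the 3β-silyloxy group), and no β-bromo radical forms that could lose bromine.

Step 27
Reactants: 35 silyl ether
Product: 36 CNP0130529.1 (target)
Conditions: HF·pyridine, THF, 0 → 25 °C
Reagents that add atoms: none
Why: Fluoride-mediated desilylation under mildly acidic conditions that leave the secondary bromide, the tertiary alcohol and the methyl ether untouched.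

Compound list
1 | 3-methylbutanal | CC(C)CC=O | starting material
2 | but-3-en-2-one | CC(=O)C=C | starting material
3 | (S)-5-oxo-2-(propan-2-yl)hexanal | CC(=O)CC[C@@H](C(C)C)C=O | intermediate
4 | (S)-4-(propan-2-yl)cyclohex-2-en-1-one | O=C1CC[C@@H](C(C)C)C=C1 | intermediate
5 | benzyl chloromethyl ether | ClCOCc1ccccc1 | starting material
6 | (4S,6S)-6-[(benzyloxy)methyl]-4-(propan-2-yl)cyclohex-2-en-1-one | O=C1[C@H](COCc2ccccc2)C[C@@H](C(C)C)C=C1 | intermediate
7 | vinylmagnesium bromide | C=C[Mg]Br | starting material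
8 | TMS enol ether of 6-(benzyloxymethyl)-3-ethenyl-4-isopropylcyclohexanone (3,4-trans; 4,6-trans) | C[Si](C)(C)OC1=C[C@@H](C=C)[C@H](C(C)C)C[C@H]1COCc1ccccc1 | intermediate
9 | (4S,6S)-6-[(benzyloxy)methyl]-3-ethenyl-4-(propan-2-yl)cyclohex-2-en-1-one | O=C1C=C(C=C)[C@H](C(C)C)C[C@H]1COCc1ccccc1 | intermediate
10 | (1R,4S,6S)-6-[(benzyloxy)methyl]-3-ethenyl-4-(propan-2-yl)cyclohex-2-en-1-ol | O[C@@H]1C=C(C=C)[C@H](C(C)C)C[C@H]1COCc1ccccc1 | intermediate
11 | methyl ether of 10 (diene) | CO[C@@H]1C=C(C=C)[C@H](C(C)C)C[C@H]1COCc1ccccc1 | intermediate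
12 | 2-methoxy-5-methyl-1,4-benzoquinone | COC1=CC(=O)C(C)=CC1=O | starting material
13 | cis-fused Diels–Alder adduct (H-4a α, H-4b α) | CO[C@H]1[C@H](COCc2ccccc2)C[C@@H](C(C)C)C3=CC[C@@]4(C)[C@@H]([C@H]13)C(=O)C(OC)=CC4=O | intermediate
14 | trans-fused adduct (H-4a β, H-4b α) | CO[C@H]1[C@H](COCc2ccccc2)C[C@@H](C(C)C)C3=CC[C@@]4(C)[C@H]([C@H]13)C(=O)C(OC)=CC4=O | intermediate
15 | 4α-hydroxy-4β-methyl-3-methoxy-2-en-1-one | CO[C@H]1[C@H](COCc2ccccc2)C[C@@H](C(C)C)C3=CC[C@@]4(C)[C@H]([C@H]13)[C@](C)(O)C(OC)=CC4=O | intermediate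
16 | 4α-hydroxy-4β-methyl-1-en-3-one | CO[C@H]1[C@H](COCc2ccccc2)C[C@@H](C(C)C)C3=CC[C@@]4(C)[C@H]([C@H]13)[C@](C)(O)C(=O)C=C4 | intermediate
17 | 1β,2β-epoxy-4α-hydroxy-3-ketone | CO[C@H]1[C@H](COCc2ccccc2)C[C@@H](C(C)C)C3=CC[C@@]4(C)[C@H]([C@H]13)[C@](C)(O)C(=O)[C@H]5O[C@@H]45 | intermediate
18 | Δ2-1β,4α-diol | CO[C@H]1[C@H](COCc2ccccc2)C[C@@H](C(C)C)C3=CC[C@@]4(C)[C@H]([C@H]13)[C@](C)(O)C=C[C@H]4O | intermediate
19 | 4α-hydroxy-4β-methyl-2-en-1-one | CO[C@H]1[C@H](COCc2ccccc2)C[C@@H](C(C)C)C3=CC[C@@]4(C)[C@H]([C@H]13)[C@](C)(O)C=CC4=O | intermediate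
20 | 3β-(pinacolboryl)-4α-hydroxy-1-ketone | CO[C@H]1[C@H](COCc2ccccc2)C[C@@H](C(C)C)C3=CC[C@@]4(C)[C@H]([C@H]13)[C@](C)(O)[C@@H](B5OC(C)(C)C(C)(C)O5)CC4=O | intermediate (not isolated)
21 | 3β,4α-dihydroxy-1-ketone | CO[C@H]1[C@H](COCc2ccccc2)C[C@@H](C(C)C)C3=CC[C@@]4(C)[C@H]([C@H]13)[C@](C)(O)[C@@H](O)CC4=O | intermediate
22 | 3β-TBS ether of 21 | CO[C@H]1[C@H](COCc2ccccc2)C[C@@H](C(C)C)C3=CC[C@@]4(C)[C@H]([C@H]13)[C@](C)(O)[C@@H](O[Si](C)(C)C(C)(C)C)CC4=O | intermediate
23 | 1,1-ethylenedioxy ketal of 22 | CO[C@H]1[C@H](COCc2ccccc2)C[C@@H](C(C)C)C3=CC[C@@]4(C)[C@H]([C@H]13)[C@](C)(O)[C@@H](O[Si](C)(C)C(C)(C)C)CC45OCCO5 | intermediate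
24 | C9 alkylborane (H-8a β, 9β-BH2) | CO[C@H]1[C@H](COCc2ccccc2)C[C@@H](C(C)C)[C@H]3[C@H](B)C[C@@]4(C)[C@H]([C@H]13)[C@](C)(O)[C@@H](O[Si](C)(C)C(C)(C)C)CC45OCCO5 | intermediate (not isolated)
25 | 9β-alcohol (H-8a β) | CO[C@H]1[C@H](COCc2ccccc2)C[C@@H](C(C)C)[C@H]3[C@H](O)C[C@@]4(C)[C@H]([C@H]13)[C@](C)(O)[C@@H](O[Si](C)(C)C(C)(C)C)CC45OCCO5 | intermediate
26 | 9-ketone, benzyl ether | CO[C@H]1[C@H](COCc2ccccc2)C[C@@H](C(C)C)[C@H]3C(=O)C[C@@]4(C)[C@H]([C@H]13)[C@](C)(O)[C@@H](O[Si](C)(C)C(C)(C)C)CC45OCCO5 | intermediate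
27 | 9-ketone, 6β-hydroxymethyl | CO[C@H]1[C@H](CO)C[C@@H](C(C)C)[C@H]3C(=O)C[C@@]4(C)[C@H]([C@H]13)[C@](C)(O)[C@@H](O[Si](C)(C)C(C)(C)C)CC45OCCO5 | intermediate
28 | 9-ketone, 6β-tosyloxymethyl (key-step precursor) | CO[C@H]1[C@H](COS(=O)(=O)c2ccc(C)cc2)C[C@@H](C(C)C)[C@H]3C(=O)C[C@@]4(C)[C@H]([C@H]13)[C@](C)(O)[C@@H](O[Si](C)(C)C(C)(C)C)CC45OCCO5 | intermediate
29 | norbornane tetracycle with C9 ketone (key-step product) | CO[C@H]1[C@H]2C[C@@H](C(C)C)[C@]3(C(=O)C[C@@]4(C)[C@H]([C@H]13)[C@](C)(O)[C@@H](O[Si](C)(C)C(C)(C)C)CC45OCCO5)C2 | intermediate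
30 | N-TBS hydrazone of 29 | CO[C@H]1[C@H]2C[C@@H](C(C)C)[C@]3(C(=NN[Si](C)(C)C(C)(C)C)C[C@@]4(C)[C@H]([C@H]13)[C@](C)(O)[C@@H](O[Si](C)(C)C(C)(C)C)CC45OCCO5)C2 | intermediate (not isolated)
31 | deoxygenated tetracycle (ketal, TBS ether) | CO[C@H]1[C@H]2C[C@@H](C(C)C)[C@]3(CC[C@@]4(C)[C@H]([C@H]13)[C@](C)(O)[C@@H](O[Si](C)(C)C(C)(C)C)CC45OCCO5)C2 | intermediate
32 | C1 ketone (TBS ether) | CO[C@H]1[C@H]2C[C@@H](C(C)C)[C@]3(CC[C@@]4(C)[C@H]([C@H]13)[C@](C)(O)[C@@H](O[Si](C)(C)C(C)(C)C)CC4=O)C2 | intermediate
33 | N-TBS hydrazone of 32 | CO[C@H]1[C@H]2C[C@@H](C(C)C)[C@]3(CC[C@@]4(C)[C@H]([C@H]13)[C@](C)(O)[C@@H](O[Si](C)(C)C(C)(C)C)CC4=NN[Si](C)(C)C(C)(C)C)C2 | intermediate (not isolated)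
34 | 1-bromo-Δ1 alkene (TBS ether) | CO[C@H]1[C@H]2C[C@@H](C(C)C)[C@]3(CC[C@@]4(C)[C@H]([C@H]13)[C@](C)(O)[C@@H](O[Si](C)(C)C(C)(C)C)C=C4Br)C2 | intermediate
35 | 1α-bromide, 3β-TBS ether | CO[C@H]1[C@H]2C[C@@H](C(C)C)[C@]3(CC[C@@]4(C)[C@H]([C@H]13)[C@](C)(O)[C@@H](O[Si](C)(C)C(C)(C)C)C[C@@H]4Br)C2 | intermediate
36 | CNP0130529.1 | CO[C@H]1[C@H]2C[C@@H](C(C)C)[C@]3(CC[C@@]4(C)[C@H]([C@H]13)[C@](C)(O)[C@@H](O)C[C@@H]4Br)C2 | target

Total step count: 27. Longest linear sequence: 27 steps (1 and 2 to 36; 5, 7 and 12 are purchased).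

Steps most likely to fail

Step 22 (key step). The tosylate may be lost by E2 elimination, or the less substituted C9=C10 enolate may be consumed in intermolecular condensation before the C8a enolate cyclises. The fallback generates the C8a enolate regiospecifically and without alkoxide. It sets out from 28: Finkelstein exchange (NaI, acetone, 50 °C) gives the primary iodide F1. Soft enolisation under thermodynamic control (TMSCl, NaI, Et3N, MeCN) then gives the tetrasubstituted C8a=C9 trimethylsilyl enol ether F2, in which the tertiary hydroxyl is silylated as well. Anhydrous benzyltrimethylammonium fluoride in THF at 0 °C unmasks only the C8a enolate, which alkylates intramolecularly (fluoride-mediated regiospecific alkylation of a silyl enol ether); the tertiary TMS ether is cleaved in the same operation, and the route is rejoined at 29.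

Step 9. The equilibrium may not favour the trans fusion, because the equatorial C5 substituent lies peri to the C4 carbonyl, so the cis isomer may persist. The fallback replaces thermodynamic by kinetic control. It sets out from 13: deprotonation with KHMDS in THF at −78 °C gives the potassium dienolate F3, which is quenched at −78 °C with acetic acid. Protonation at C4a from the β-face, opposite the adjacent axial angular methyl, should give 14, where the route is rejoined.

Step 13. Condensation of hydrazine with the hindered C3 carbonyl next to the quaternary carbinol may be slow, and the intermediate vinyl diazene may decompose without giving the allylic alcohol. The fallback reduces first and then moves the oxygen by epoxide opening. It sets out from 16: hydroxyl-directed reduction (Me4NBH(OAc)3, AcOH–MeCN, −20 °C) gives the 3β,4α-diol F4. Vanadium-catalysed, hydroxyl-directed epoxidation (VO(acac)2, TBHP, CH2Cl2) gives the 1β,2β-epoxy diol F5 without touching the C8a=C9 alkene. Silylation of the secondary hydroxyl (TBSCl, imidazole, DMF) gives the epoxy silyl ether F6, and trans-diaxial hydride opening at C2 (LiEt3BH, THF, 0 °C) gives the 1β-alcohol F7. Dess–Martin oxidation rejoins the route at 22, so steps 13 to 16 are bypassed.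

Further compounds
F1 | step 22 | 6β-(iodomethyl) 9-ketone | CO[C@H]1[C@H](CI)C[C@@H](C(C)C)[C@H]3C(=O)C[C@@]4(C)[C@H]([C@H]13)[C@](C)(O)[C@@H](O[Si](C)(C)C(C)(C)C)CC45OCCO5
F2 | step 22 | C8a=C9 trimethylsilyl enol ether of F1 with 4-O-TMS | CO[C@H]1[C@H](CI)C[C@@H](C(C)C)C3=C(O[Si](C)(C)C)C[C@@]4(C)[C@H]([C@H]13)[C@](C)(O[Si](C)(C)C)[C@@H](O[Si](C)(C)C(C)(C)C)CC45OCCO5
F3 | step 9 | potassium C4=C4a dienolate of 13 | CO[C@H]1[C@H](COCc2ccccc2)C[C@@H](C(C)C)C3=CC[C@@]4(C)C([C@H]13)=C([O-])C(OC)=CC4=O.[K+]
F4 | step 13 | Δ1-3β,4α-diol | CO[C@H]1[C@H](COCc2ccccc2)C[C@@H](C(C)C)C3=CC[C@@]4(C)[C@H]([C@H]13)[C@](C)(O)[C@@H](O)C=C4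
F5 | step 13 | 1β,2β-epoxy-3β,4α-diol | CO[C@H]1[C@H](COCc2ccccc2)C[C@@H](C(C)C)C3=CC[C@@]4(C)[C@H]([C@H]13)[C@](C)(O)[C@@H](O)[C@H]5O[C@@H]45
F6 | step 13 | 3β-TBS ether of F5 | CO[C@H]1[C@H](COCc2ccccc2)C[C@@H](C(C)C)C3=CC[C@@]4(C)[C@H]([C@H]13)[C@](C)(O)[C@@H](O[Si](C)(C)C(C)(C)C)[C@H]5O[C@@H]45
F7 | step 13 | 1β-alcohol, 3β-TBS ether | CO[C@H]1[C@H](COCc2ccccc2)C[C@@H](C(C)C)C3=CC[C@@]4(C)[C@H]([C@H]13)[C@](C)(O)[C@@H](O[Si](C)(C)C(C)(C)C)C[C@H]4O
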